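**Retrosynthetic overview**
- The target comes from its 5,2',4'-tri-O-benzyl ether by hydrogenolysis; rings A and B are bought as benzenoid starting materials, and ring C is the only ring built, formed last.
- Ring C comes from acid-triggered MOM removal and cyclodehydration of a 2-methoxy-1,3-diaryl-1,3-diketone; a benzyl ether on the future O5 leaves only the phenol next to the methoxy group free to close, which fixes 8-OMe.
- The diketone comes from an intermolecular crossed Claisen condensation (C2–C3 bond): lithium enolate of the ring A ω-methoxy ketone plus the ring B aroyl chloride.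
- The ring A ketone comes from mirror-symmetric 5-benzyloxy-2-methoxy-1,3-bis(MOM-oxy)benzene (bromination, Br/Li exchange, Weinreb amide), itself from methyl 3,5-dihydroxy-4-methoxybenzoate by Baeyer–Villiger excision of the carboxyl carbon.
- The ring B acid chloride comes from 2,4-bis(benzyloxy)-1-methoxybenzene (Vilsmeier formylation, Pinnick oxidation), itself from 3-(benzyloxy)-4-methoxybenzaldehyde (Baeyer–Villiger, benzylation).

Assumption: the target is achiral (no stereocentre, no stereo descriptor in its SMILES), so its constitution alone defines the requested single compound.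

**Ring A fragment**

Step 1
Reactants: 1 methyl 3,5-dihydroxy-4-methoxybenzoate
Product: 2 methyl 4-methoxy-3,5-bis(methoxymethoxy)benzoate
Conditions: MOMCl (3 equiv), i-Pr2NEt (4 equiv), CH2Cl2, 0 °C to rt
Reagents that add atoms: chloromethyl methyl ether (MOMCl), COCCl
Why: Standard O-alkylation of both phenols as MOM acetals leaves the ester untouched and keeps the ring mirror-symmetric.

Step 2
Reactants: 2 methyl 4-methoxy-3,5-bis(methoxymethoxy)benzoate
Product: 3 [4-methoxy-3,5-bis(methoxymethoxy)phenyl]methanol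
Conditions: LiAlH4, THF, 0 °C; then H2O, aq. NaOH
Reagents that add atoms: none
Why: Hydride reduction of the aryl ester gives the benzylic alcohol, and acetal and methyl ethers are inert to LiAlH4.

Step 3
Reactants: 3 [4-methoxy-3,5-bis(methoxymethoxy)phenyl]methanol
Product: 4 4-methoxy-3,5-bis(methoxymethoxy)benzaldehyde
Conditions: MnO2 (activated, 10 equiv), CH2Cl2, rt
Reagents that add atoms: none
Why: Activated MnO2 oxidises benzylic alcohols selectively and stops at the aldehyde.

Step 4
Reactants: 4 4-methoxy-3,5-bis(methoxymethoxy)benzaldehyde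
Product: 6 4-methoxy-3,5-bis(methoxymethoxy)phenol, via aryl formate 5 (not isolated)
Conditions: mCPBA, CH2Cl2, 0 °C to rt; aq. NaHCO3 wash; then K2CO3 (cat.), MeOH, rt
Reagents that add atoms: 3-chloroperoxybenzoic acid (mCPBA), OOC(=O)c1cccc(Cl)c1
Why: Baeyer–Villiger oxidation with migration of the electron-rich p-methoxyaryl group gives the aryl formate, which mild methanolysis cleaves to the phenol, so the carbon substituent is replaced by oxygen.

Step 5
Reactants: 6 4-methoxy-3,5-bis(methoxymethoxy)phenol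
Product: 7 5-(benzyloxy)-2-methoxy-1,3-bis(methoxymethoxy)benzene
Conditions: BnBr, K2CO3, DMF, rt
Reagents that add atoms: benzyl bromide, BrCc1ccccc1
Why: Williamson etherification of the only free phenol puts a benzyl group on the oxygen that will become O5.

Step 6
Reactants: 7 5-(benzyloxy)-2-methoxy-1,3-bis(methoxymethoxy)benzene
Product: 8 1-(benzyloxy)-2-bromo-4-methoxy-3,5-bis(methoxymethoxy)benzene
Conditions: NBS (1.0 equiv), MeCN, 0 °C
Reagents that add atoms: N-bromosuccinimide, O=C1CCC(=O)N1Br
Why: Electrophilic aromatic bromination can only give one monobromide because the two remaining ring C–H positions are equivalent by symmetry and strongly activated.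

Step 7
Reactants: 8 1-(benzyloxy)-2-bromo-4-methoxy-3,5-bis(methoxymethoxy)benzene, 9 N,2-dimethoxy-N-methylacetamide
Product: 11 1-[6-(benzyloxy)-3-methoxy-2,4-bis(methoxymethoxy)phenyl]-2-methoxyethan-1-one, via aryllithium 10 (not isolated)
Conditions: n-BuLi (1.05 equiv), THF, −78 °C; then 9, −78 to 0 °C; aq. NH4Cl
Reagents that add atoms: none
Why: Bromine–lithium exchange at −78 °C gives the aryllithium without touching the benzyl ether, and Weinreb amide acylation stops at the ketone because the chelated tetrahedral adduct survives until work-up.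

**Ring B fragment**

Step 8
Reactants: 12 3-(benzyloxy)-4-methoxybenzaldehyde
Product: 14 3-(benzyloxy)-4-methoxyphenol, via aryl formate 13 (not isolated)
Conditions: mCPBA, CH2Cl2, rt; aq. NaHCO3 wash; then K2CO3 (cat.), MeOH, rt
Reagents that add atoms: 3-chloroperoxybenzoic acid (mCPBA), OOC(=O)c1cccc(Cl)c1
Why: Baeyer–Villiger oxidation of a p-methoxybenzaldehyde followed by formate methanolysis is a dependable aldehyde-to-phenol conversion.

Step 9
Reactants: 14 3-(benzyloxy)-4-methoxyphenol
Product: 15 2,4-bis(benzyloxy)-1-methoxybenzene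
Conditions: BnBr, K2CO3, DMF, 50 °C
Reagents that add atoms: benzyl bromide, BrCc1ccccc1
Why: Williamson etherification of the free phenol completes the 1,2,4-trioxygenated arene with methyl on the correct oxygen.

Step 10
Reactants: 15 2,4-bis(benzyloxy)-1-methoxybenzene
Product: 17 2,4-bis(benzyloxy)-5-methoxybenzaldehyde, via aryl iminium salt 16 (not isolated)
Conditions: POCl3, DMF, 0 to 70 °C; then ice-water
Reagents that add atoms: N,N-dimethylformamide, CN(C)C=O; water, O
Why: Vilsmeier–Haack formylation attacks the position para to one benzyloxy group and ortho to the other, the same selectivity that turns 1,2,4-trimethoxybenzene into 2,4,5-trimethoxybenzaldehyde.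

Step 11
Reactants: 17 2,4-bis(benzyloxy)-5-methoxybenzaldehyde
Product: 18 2,4-bis(benzyloxy)-5-methoxybenzoic acid
Conditions: NaClO2, NaH2PO4, 2-methyl-2-butene, t-BuOH/H2O, rt
Reagents that add atoms: sodium chlorite, [Na+].[O-]Cl=O
Why: Pinnick oxidation with an alkene scavenger for hypochlorous acid gives the acid without chlorinating the electron-rich ring.

Step 12
Reactants: 18 2,4-bis(benzyloxy)-5-methoxybenzoic acid
Product: 19 2,4-bis(benzyloxy)-5-methoxybenzoyl chloride
Conditions: (COCl)2, DMF (cat.), CH2Cl2, 0 °C to rt; used crude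
Reagents that add atoms: oxalyl chloride, O=C(Cl)C(Cl)=O
Why: DMF-catalysed acyl chloride formation is mild enough for benzyl ethers and gives only gaseous by-products.

**Fragment union and endgame**

Step 13
Reactants: 11 1-[6-(benzyloxy)-3-methoxy-2,4-bis(methoxymethoxy)phenyl]-2-methoxyethan-1-one, 19 2,4-bis(benzyloxy)-5-methoxybenzoyl chloride
Product: 21 1-[6-(benzyloxy)-3-methoxy-2,4-bis(methoxymethoxy)phenyl]-3-[2,4-bis(benzyloxy)-5-methoxyphenyl]-2-methoxypropane-1,3-dione (racemic), via lithium enolate 20 (not isolated)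
Conditions: LiN(SiMe3)2 (2.2 equiv), THF, −78 °C; then 19, −78 to 0 °C; aq. NH4Cl
Reagents that add atoms: none
Why: In this crossed Claisen condensation the chelated lithium Z-enolate is C-acylated by the aroyl chloride, the second equivalent of base drives it by deprotonating the more acidic 1,3-diketone, and the new CH(OMe) centre is racemic and disappears in step 14.

Step 14
Reactants: 21 1-[6-(benzyloxy)-3-methoxy-2,4-bis(methoxymethoxy)phenyl]-3-[2,4-bis(benzyloxy)-5-methoxyphenyl]-2-methoxypropane-1,3-dione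
Product: 24 5-(benzyloxy)-2-[2,4-bis(benzyloxy)-5-methoxyphenyl]-7-hydroxy-3,8-dimethoxy-4H-chromen-4-one, via dihydroxy diketone 22 (not isolated), via cyclic hemiketal 23 (not isolated)
Conditions: 3 M HCl, MeOH/THF, 55 °C
Reagents that add atoms: none
Why: Acid methanolysis of both MOM acetals frees the phenol ortho to the ketone, which closes onto the distal carbonyl and dehydrates to the chromone (cyclodehydration), and only the 8-methoxy isomer can form because the other ortho oxygen stays benzylated.

Step 15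
Reactants: 24 5-(benzyloxy)-2-[2,4-bis(benzyloxy)-5-methoxyphenyl]-7-hydroxy-3,8-dimethoxy-4H-chromen-4-one
Product: 25 5,7-dihydroxy-2-(2,4-dihydroxy-5-methoxyphenyl)-3,8-dimethoxy-4H-chromen-4-one
Conditions: H2 (1 atm), 10% Pd/C, THF/MeOH, rt
Reagents that add atoms: none
Why: Catalytic hydrogenolysis removes the three aryl benzyl ethers while methyl ethers and the chromone core stay intact, and the target has no stereocentre to set.

**Compound list**
1 | methyl 3,5-dihydroxy-4-methoxybenzoate | COC(=O)c1cc(O)c(OC)c(O)c1 | starting material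
2 | methyl 4-methoxy-3,5-bis(methoxymethoxy)benzoate | COCOc1cc(C(=O)OC)cc(OCOC)c1OC | intermediate
3 | [4-methoxy-3,5-bis(methoxymethoxy)phenyl]methanol | COCOc1cc(CO)cc(OCOC)c1OC | intermediate
4 | 4-methoxy-3,5-bis(methoxymethoxy)benzaldehyde | COCOc1cc(C=O)cc(OCOC)c1OC | intermediate
5 | 4-methoxy-3,5-bis(methoxymethoxy)phenyl formate | COCOc1cc(OC=O)cc(OCOC)c1OC | intermediate
6 | 4-methoxy-3,5-bis(methoxymethoxy)phenol | COCOc1cc(O)cc(OCOC)c1OC | intermediate
7 | 5-(benzyloxy)-2-methoxy-1,3-bis(methoxymethoxy)benzene | COCOc1cc(OCc2ccccc2)cc(OCOC)c1OC | intermediate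
8 | 1-(benzyloxy)-2-bromo-4-methoxy-3,5-bis(methoxymethoxy)benzene | COCOc1cc(OCc2ccccc2)c(Br)c(OCOC)c1OC | intermediate
9 | N,2-dimethoxy-N-methylacetamide | COCC(=O)N(C)OC | starting material
10 | [6-(benzyloxy)-3-methoxy-2,4-bis(methoxymethoxy)phenyl]lithium | COCOc1cc(OCc2ccccc2)c([Li])c(OCOC)c1OC | intermediate
11 | 1-[6-(benzyloxy)-3-methoxy-2,4-bis(methoxymethoxy)phenyl]-2-methoxyethan-1-one | COCOc1cc(OCc2ccccc2)c(C(=O)COC)c(OCOC)c1OC | intermediate
12 | 3-(benzyloxy)-4-methoxybenzaldehyde | COc1ccc(C=O)cc1OCc1ccccc1 | starting material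
13 | 3-(benzyloxy)-4-methoxyphenyl formate | COc1ccc(OC=O)cc1OCc1ccccc1 | intermediate
14 | 3-(benzyloxy)-4-methoxyphenol | COc1ccc(O)cc1OCc1ccccc1 | intermediate
15 | 2,4-bis(benzyloxy)-1-methoxybenzene | COc1ccc(OCc2ccccc2)cc1OCc1ccccc1 | intermediate
16 | N-{[2,4-bis(benzyloxy)-5-methoxyphenyl]methylidene}-N-methylmethanaminium dichlorophosphate | COc1cc(C=[N+](C)C)c(OCc2ccccc2)cc1OCc1ccccc1.[O-]P(=O)(Cl)Cl | intermediate
17 | 2,4-bis(benzyloxy)-5-methoxybenzaldehyde | COc1cc(C=O)c(OCc2ccccc2)cc1OCc1ccccc1 | intermediate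
18 | 2,4-bis(benzyloxy)-5-methoxybenzoic acid | COc1cc(C(=O)O)c(OCc2ccccc2)cc1OCc1ccccc1 | intermediate
19 | 2,4-bis(benzyloxy)-5-methoxybenzoyl chloride | COc1cc(C(Cl)=O)c(OCc2ccccc2)cc1OCc1ccccc1 | intermediate
20 | lithium (Z)-1-[6-(benzyloxy)-3-methoxy-2,4-bis(methoxymethoxy)phenyl]-2-methoxyethen-1-olate | [Li+].[O-]/C(=C\OC)c1c(OCc2ccccc2)cc(OCOC)c(OC)c1OCOC | intermediate
21 | 1-[6-(benzyloxy)-3-methoxy-2,4-bis(methoxymethoxy)phenyl]-3-[2,4-bis(benzyloxy)-5-methoxyphenyl]-2-methoxypropane-1,3-dione (racemic) | COCOc1cc(OCc2ccccc2)c(C(=O)C(OC)C(=O)c2cc(OC)c(OCc3ccccc3)cc2OCc2ccccc2)c(OCOC)c1OC | intermediate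
22 | 1-[6-(benzyloxy)-2,4-dihydroxy-3-methoxyphenyl]-3-[2,4-bis(benzyloxy)-5-methoxyphenyl]-2-methoxypropane-1,3-dione (racemic) | COc1c(O)cc(OCc2ccccc2)c(C(=O)C(OC)C(=O)c2cc(OC)c(OCc3ccccc3)cc2OCc2ccccc2)c1O | intermediate
23 | 5-(benzyloxy)-2-[2,4-bis(benzyloxy)-5-methoxyphenyl]-2,7-dihydroxy-3,8-dimethoxy-2,3-dihydro-4H-chromen-4-one (racemic diastereomer mixture) | COc1cc(C2(O)Oc3c(OC)c(O)cc(OCc4ccccc4)c3C(=O)C2OC)c(OCc2ccccc2)cc1OCc1ccccc1 | intermediate
24 | 5-(benzyloxy)-2-[2,4-bis(benzyloxy)-5-methoxyphenyl]-7-hydroxy-3,8-dimethoxy-4H-chromen-4-one | COc1cc(-c2oc3c(OC)c(O)cc(OCc4ccccc4)c3c(=O)c2OC)c(OCc2ccccc2)cc1OCc1ccccc1 | intermediate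
25 | 5,7-dihydroxy-2-(2,4-dihydroxy-5-methoxyphenyl)-3,8-dimethoxy-4H-chromen-4-one (5,7,2',4'-tetrahydroxy-3,8,5'-trimethoxyflavone) | COc1cc(-c2oc3c(OC)c(O)cc(O)c3c(=O)c2OC)c(O)cc1O | target

**Step count**
Total: 15 steps (7 for ring A, 5 for ring B, 3 for union and endgame).
Longest linear sequence: 10 steps (steps 1–7, then 13–15).

**Three steps most likely to fail, with fallbacks**

Step 13 (crossed Claisen condensation). The hindered α-methoxy enolate may be O-acylated or acylated twice. The fallback sets out from ketone 11, uses aldehyde 17 in place of acid chloride 19, and returns at diketone 21. Aldol addition of lithium enolate 20 (LiN(SiMe3)2, THF, −78 °C) to aldehyde 17 gives, as a diastereomer mixture, the β-hydroxy ketone 1-[6-(benzyloxy)-3-methoxy-2,4-bis(methoxymethoxy)phenyl]-3-[2,4-bis(benzyloxy)-5-methoxyphenyl]-3-hydroxy-2-methoxypropan-1-one F1. Dess–Martin periodinane (NaHCO3, CH2Cl2, rt) then oxidises it to diketone 21. Steps 11 and 12 are then not needed.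

Step 7 (aryllithium plus Weinreb amide). The basic, doubly ortho-substituted aryllithium may deprotonate amide 9 instead of adding to it. The fallback sets out from bromide 8 and returns at ketone 11. After the same Br/Li exchange to aryllithium 10, a DMF quench gives the non-enolisable aldehyde 6-(benzyloxy)-3-methoxy-2,4-bis(methoxymethoxy)benzaldehyde F2. Tin–lithium exchange of Bu3SnCH2OMe with n-BuLi (THF, −78 °C) gives methoxymethyllithium F3, which adds to the aldehyde to give racemic 1-[6-(benzyloxy)-3-methoxy-2,4-bis(methoxymethoxy)phenyl]-2-methoxyethan-1-ol F4. Dess–Martin oxidation of this alcohol gives ketone 11.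

Step 15 (hydrogenolysis). The chromone C2–C3 double bond could be over-reduced, or cleavage of the hindered 5-O-benzyl ether could stall. The fallback sets out from 24 and returns at target 25. It uses Lewis-acid debenzylation with BCl3 and pentamethylbenzene as benzyl-cation scavenger (CH2Cl2, −78 °C, MeOH quench). This cleaves aryl benzyl ethers without reducing anything and should leave the methyl ethers intact at that temperature. It makes no new compound (F0).

**Further compounds**
F1 | step 13 | 1-[6-(benzyloxy)-3-methoxy-2,4-bis(methoxymethoxy)phenyl]-3-[2,4-bis(benzyloxy)-5-methoxyphenyl]-3-hydroxy-2-methoxypropan-1-one (diastereomer mixture) | COCOc1cc(OCc2ccccc2)c(C(=O)C(OC)C(O)c2cc(OC)c(OCc3ccccc3)cc2OCc2ccccc2)c(OCOC)c1OC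
F2 | step 7 | 6-(benzyloxy)-3-methoxy-2,4-bis(methoxymethoxy)benzaldehyde | COCOc1cc(OCc2ccccc2)c(C=O)c(OCOC)c1OC
F3 | step 7 | methoxymethyllithium | [Li]COC
F4 | step 7 | 1-[6-(benzyloxy)-3-methoxy-2,4-bis(methoxymethoxy)phenyl]-2-methoxyethan-1-ol (racemic) | COCOc1cc(OCc2ccccc2)c(C(O)COC)c(OCOC)c1OC
F0 | step 15 | none | none
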